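**Retrosynthetic overview**
Ring numbering: C1 = CH bearing the alkenyl group, C2 = CH bearing the 3-oxobutyl chain, C3 = CMe2, C4 = CH2. C2, C3, the two methyl groups and the oxobutyl chain together are the unbroken carbon skeleton of 6-methylhept-5-en-2-one, so the only ring (the cyclobutane) lacks just the two-carbon unit C1–C4.
Ester C–O (last step): target ⇒ linoleic acid 20 + keto alcohol 19; 19 ⇒ protected alkene 18 ⇒ ketone 17 (methylenation) ⇒ trans aldehyde 13 + TBSO(CH2)3MgBr 15.
13 ⇒ cyclobutanone 8 by one-carbon homologation at C1: non-basic methylenation, hydroboration, oxidation, then equilibration to trans.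
8 ⇒ [2+2] of sulcatone ketal 2 with the keteniminium ion from chiral acetamide 4. This forms C1–C2 and C3–C4, closes the ring and sets C2; C1 is later set relative to C2 under thermodynamic control.

Key step: step 3

Assumption: the sense of induction of the (2R,5R)-auxiliary on this acyclic alkene cannot be derived with certainty, so it is taken to give (S)-8; should the first run show the opposite sense, the equally available (2S,5S)-amine is used in steps 2 and 3 with nothing else changed.

**Step 1**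
Reactants: 1 6-methylhept-5-en-2-one
Product: 2 2-methyl-2-(4-methylpent-3-en-1-yl)-1,3-dioxolane
Conditions: HOCH2CH2OH, p-TsOH·H2O (cat.), toluene, Dean–Stark, reflux
Reagents that add atoms: ethane-1,2-diol, OCCO
Why: Acid-catalysed ketalisation with azeotropic removal of water is routine for methyl ketones, and catalytic p-TsOH in toluene does not protonate the isolated trisubstituted alkene.

**Step 2**
Reactants: 3 (2R,5R)-2,5-dimethylpyrrolidine
Product: 4 1-[(2R,5R)-2,5-dimethylpyrrolidin-1-yl]ethan-1-one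
Conditions: Ac2O, Et3N, DMAP (cat.), CH2Cl2, 0 °C → rt
Reagents that add atoms: acetic anhydride, CC(=O)OC(C)=O
Why: DMAP-catalysed N-acylation of a secondary amine with an anhydride leaves both ring stereocentres untouched.

**Step 3**
Reactants: 4 1-[(2R,5R)-2,5-dimethylpyrrolidin-1-yl]ethan-1-one; 2 2-methyl-2-(4-methylpent-3-en-1-yl)-1,3-dioxolane (slight excess)
Product: 8 (2S)-3,3-dimethyl-2-[2-(2-methyl-1,3-dioxolan-2-yl)ethyl]cyclobutan-1-one, via O-triflyloxyiminium triflate 5 (not isolated), via keteniminium triflate 6 (not isolated), via cyclobutaniminium triflate 7 (not isolated)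
Conditions: 4, Tf2O, ClCH2CH2Cl, −15 °C; then 2 + 2,4,6-collidine, −15 → 60 °C; then sat. aq. NaHCO3, CH2Cl2, rt
Reagents that add atoms: water, O; trifluoromethanesulfonic anhydride, O=S(=O)(C(F)(F)F)OS(=O)(=O)C(F)(F)F (its atoms stay only in 5, 6 and 7)
Why: Tf2O O-sulfonylates 4 to 5 before the ketal is present; collidine then removes an acetyl proton with loss of triflate to give 6, whose electrophilic central carbon (future C1) is attacked by the less substituted alkene carbon C2 of 2 while charge builds on tertiary C3, the enamine-like CH2 terminus (future C4) closes onto C3 to give 7, and water hydrolyses 7 to 8. The closest known reaction type is the intermolecular keteniminium–alkene [2+2] cycloaddition of tertiary acetamides activated by Tf2O and collidine, including its auxiliary-controlled form with C2-symmetric pyrrolidine amides. The cyclobutane closes in an intermolecular, asynchronous polar [2+2] mode in which C1–C2 runs ahead of C3–C4. The only new stereocentre, C2, is set by the auxiliary: its C2 axis makes both faces of the C=N π* orbital equivalent, and on each face one pyrrolidine methyl group blocks one quadrant, so the alkene should bond through the face that places its ketal-bearing chain in the open quadrant. The step needs regioselectivity, which the tertiary-versus-secondary cation difference between C3 and C2 secures, and chemoselectivity for the alkene over the ketal oxygens, which consuming Tf2O first and buffering with collidine secure. It also needs configurational stability at C2, which holds because enamine or enol formation would put a double bond inside the four-membered ring and because the hydrolysis is bicarbonate-buffered.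

**Step 4**
Reactants: 8 (2S)-3,3-dimethyl-2-[2-(2-methyl-1,3-dioxolan-2-yl)ethyl]cyclobutan-1-one
Product: 9 2-{2-[(1S)-2,2-dimethyl-4-methylidenecyclobutyl]ethyl}-2-methyl-1,3-dioxolane
Conditions: Cp2TiMe2 (2.5 equiv), toluene–THF, 70 °C, dark
Reagents that add atoms: dimethyltitanocene Cp2TiMe2, [CH3-].[CH3-].[Ti+4].c1cc[cH-]c1.c1cc[cH-]c1
Why: In the Petasis methylenation the non-basic carbene Cp2Ti=CH2 adds to the strained, electrophilic cyclobutanone carbonyl by [2+2]/cycloreversion without enolisation, so C2 should keep its configuration and the ketal is inert.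

**Step 5**
Reactants: 9 2-{2-[(1S)-2,2-dimethyl-4-methylidenecyclobutyl]ethyl}-2-methyl-1,3-dioxolane
Product: 11 {(1R,2R)-3,3-dimethyl-2-[2-(2-methyl-1,3-dioxolan-2-yl)ethyl]cyclobutyl}methanol (cis isomer expected to predominate), via B-alkyl-9-BBN adduct 10 (not isolated)
Conditions: 9-BBN, THF, 0 °C → rt; then NaOH, H2O2, 0 °C → rt
Reagents that add atoms: hydrogen peroxide, OO; 9-borabicyclo[3.3.1]nonane, B1C2CCCC1CCC2 (boron stays only in 10)
Why: Anti-Markovnikov hydroboration–oxidation puts boron on the exocyclic CH2, and 9-BBN should approach opposite the C2 chain so that H lands on C1 anti to it and CH2OH comes out mainly cis, which does not matter because C1 is equilibrated in step 7.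

**Step 6**
Reactants: 11 {(1R,2R)-3,3-dimethyl-2-[2-(2-methyl-1,3-dioxolan-2-yl)ethyl]cyclobutyl}methanol
Product: 12 (1R,2R)-3,3-dimethyl-2-[2-(2-methyl-1,3-dioxolan-2-yl)ethyl]cyclobutane-1-carbaldehyde (cis)
Conditions: Dess–Martin periodinane, pyridine, CH2Cl2, 0 °C → rt
Reagents that add atoms: none
Why: The pyridine-buffered Dess–Martin oxidation stops at the aldehyde and spares the ketal.

**Step 7**
Reactants: 12 (1R,2R)-3,3-dimethyl-2-[2-(2-methyl-1,3-dioxolan-2-yl)ethyl]cyclobutane-1-carbaldehyde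
Product: 13 (1S,2R)-3,3-dimethyl-2-[2-(2-methyl-1,3-dioxolan-2-yl)ethyl]cyclobutane-1-carbaldehyde (trans)
Conditions: DBU (0.3 equiv), CH2Cl2, rt; chromatography, residual cis isomer resubmitted
Reagents that add atoms: none
Why: Base-mediated epimerisation through the aldehyde enolate is thermodynamically controlled and should favour the trans-1,2-disubstituted cyclobutane, where the formyl group avoids the C2 chain, while C2 has no acidifying neighbour left and is untouched.

**Step 8**
Reactants: 13 (1S,2R)-3,3-dimethyl-2-[2-(2-methyl-1,3-dioxolan-2-yl)ethyl]cyclobutane-1-carbaldehyde; 14 (3-bromopropoxy)(tert-butyl)dimethylsilane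
Product: 16 4-[(tert-butyldimethylsilyl)oxy]-1-{(1S,2R)-3,3-dimethyl-2-[2-(2-methyl-1,3-dioxolan-2-yl)ethyl]cyclobutyl}butan-1-ol (both carbinol epimers), via Grignard reagent 15 (not isolated)
Conditions: 14, Mg, THF, 40 °C; then 13, THF, −78 → 0 °C; sat. aq. NH4Cl
Reagents that add atoms: magnesium, [Mg] (stays only in 15)
Why: Grignard formation and 1,2-addition to an aldehyde at low temperature outruns enolisation, and the new carbinol centre needs no control because step 9 removes it.

**Step 9**
Reactants: 16 4-[(tert-butyldimethylsilyl)oxy]-1-{(1S,2R)-3,3-dimethyl-2-[2-(2-methyl-1,3-dioxolan-2-yl)ethyl]cyclobutyl}butan-1-ol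
Product: 17 4-[(tert-butyldimethylsilyl)oxy]-1-{(1S,2R)-3,3-dimethyl-2-[2-(2-methyl-1,3-dioxolan-2-yl)ethyl]cyclobutyl}butan-1-one
Conditions: Dess–Martin periodinane, pyridine, CH2Cl2, rt
Reagents that add atoms: none
Why: The Dess–Martin oxidation of a secondary alcohol runs under near-neutral conditions that leave the silyl ether, the ketal and the trans C1 centre alone.

**Step 10**
Reactants: 17 4-[(tert-butyldimethylsilyl)oxy]-1-{(1S,2R)-3,3-dimethyl-2-[2-(2-methyl-1,3-dioxolan-2-yl)ethyl]cyclobutyl}butan-1-one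
Product: 18 tert-butyl[(4-{(1S,2R)-3,3-dimethyl-2-[2-(2-methyl-1,3-dioxolan-2-yl)ethyl]cyclobutyl}pent-4-en-1-yl)oxy]dimethylsilane
Conditions: MePPh3Br, KOt-Bu, THF, 0 °C → rt
Reagents that add atoms: methyltriphenylphosphonium bromide, C[P+](c1ccccc1)(c1ccccc1)c1ccccc1.[Br-]
Why: Wittig methylenation of a dialkyl ketone is reliable, and any reversible enolisation at C1 by the ylide returns to the trans isomer, which is already the more stable one.

**Step 11**
Reactants: 18 tert-butyl[(4-{(1S,2R)-3,3-dimethyl-2-[2-(2-methyl-1,3-dioxolan-2-yl)ethyl]cyclobutyl}pent-4-en-1-yl)oxy]dimethylsilane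
Product: 19 4-[(1S,2R)-3,3-dimethyl-2-(3-oxobutyl)cyclobutyl]pent-4-en-1-ol
Conditions: 1 M aq. HCl, THF, rt
Reagents that add atoms: water, O
Why: Dilute aqueous acid hydrolyses the primary TBS ether and the dioxolane in one operation, is too weak to protonate the 1,1-disubstituted alkene, and is applied before the skipped diene is present.

**Step 12**
Reactants: 19 4-[(1S,2R)-3,3-dimethyl-2-(3-oxobutyl)cyclobutyl]pent-4-en-1-ol; 20 linoleic acid, (9Z,12Z)-octadeca-9,12-dienoic acid
Product: 21 IN0146, 4-[(1S,2R)-3,3-dimethyl-2-(3-oxobutyl)cyclobutyl]pent-4-en-1-yl (9Z,12Z)-octadeca-9,12-dienoate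
Conditions: DCC, DMAP (cat.), CH2Cl2, 0 °C → rt, argon
Reagents that add atoms: none
Why: The Steglich esterification acylates the unhindered primary alcohol under neutral conditions that do not move the Z,Z-diene, the exocyclic alkene or either ring stereocentre.

**Compound list**
1 | 6-methylhept-5-en-2-one | CC(=O)CCC=C(C)C | starting material
2 | 2-methyl-2-(4-methylpent-3-en-1-yl)-1,3-dioxolane | CC(C)=CCCC1(C)OCCO1 | intermediate
3 | (2R,5R)-2,5-dimethylpyrrolidine | N1[C@H](C)CC[C@H]1C | starting material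
4 | 1-[(2R,5R)-2,5-dimethylpyrrolidin-1-yl]ethan-1-one | CC(=O)N1[C@H](C)CC[C@H]1C | intermediate
5 | (2R,5R)-2,5-dimethyl-1-[1-(trifluoromethanesulfonyloxy)ethylidene]pyrrolidin-1-ium triflate | CC(OS(=O)(=O)C(F)(F)F)=[N+]1[C@H](C)CC[C@H]1C.[O-]S(=O)(=O)C(F)(F)F | intermediate
6 | (2R,5R)-1-ethenylidene-2,5-dimethylpyrrolidin-1-ium triflate | C=C=[N+]1[C@H](C)CC[C@H]1C.[O-]S(=O)(=O)C(F)(F)F | intermediate
7 | (2R,5R)-1-{(2S)-3,3-dimethyl-2-[2-(2-methyl-1,3-dioxolan-2-yl)ethyl]cyclobutylidene}-2,5-dimethylpyrrolidin-1-ium triflate | [N+]1(=C2CC(C)(C)[C@@H]2CCC3(C)OCCO3)[C@H](C)CC[C@H]1C.[O-]S(=O)(=O)C(F)(F)F | intermediate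
8 | (2S)-3,3-dimethyl-2-[2-(2-methyl-1,3-dioxolan-2-yl)ethyl]cyclobutan-1-one | O=C1CC(C)(C)[C@@H]1CCC2(C)OCCO2 | intermediate
9 | 2-{2-[(1S)-2,2-dimethyl-4-methylidenecyclobutyl]ethyl}-2-methyl-1,3-dioxolane | C=C1CC(C)(C)[C@@H]1CCC2(C)OCCO2 | intermediate
10 | cis B-(cyclobutylmethyl)-9-BBN adduct of 9 | C1CC2CCCC(C1)B2C[C@@H]3CC(C)(C)[C@@H]3CCC4(C)OCCO4 | intermediate
11 | {(1R,2R)-3,3-dimethyl-2-[2-(2-methyl-1,3-dioxolan-2-yl)ethyl]cyclobutyl}methanol (cis) | OC[C@@H]1CC(C)(C)[C@@H]1CCC2(C)OCCO2 | intermediate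
12 | (1R,2R)-3,3-dimethyl-2-[2-(2-methyl-1,3-dioxolan-2-yl)ethyl]cyclobutane-1-carbaldehyde (cis) | O=C[C@@H]1CC(C)(C)[C@@H]1CCC2(C)OCCO2 | intermediate
13 | (1S,2R)-3,3-dimethyl-2-[2-(2-methyl-1,3-dioxolan-2-yl)ethyl]cyclobutane-1-carbaldehyde (trans) | O=C[C@H]1CC(C)(C)[C@@H]1CCC2(C)OCCO2 | intermediate
14 | (3-bromopropoxy)(tert-butyl)dimethylsilane (commercial; also one step from 3-bromopropan-1-ol) | CC(C)(C)[Si](C)(C)OCCCBr | starting material
15 | {3-[(tert-butyldimethylsilyl)oxy]propyl}magnesium bromide | CC(C)(C)[Si](C)(C)OCCC[Mg]Br | intermediate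
16 | 4-[(tert-butyldimethylsilyl)oxy]-1-{(1S,2R)-3,3-dimethyl-2-[2-(2-methyl-1,3-dioxolan-2-yl)ethyl]cyclobutyl}butan-1-ol (carbinol epimers) | CC(C)(C)[Si](C)(C)OCCCC(O)[C@H]1CC(C)(C)[C@@H]1CCC2(C)OCCO2 | intermediate
17 | 4-[(tert-butyldimethylsilyl)oxy]-1-{(1S,2R)-3,3-dimethyl-2-[2-(2-methyl-1,3-dioxolan-2-yl)ethyl]cyclobutyl}butan-1-one | CC(C)(C)[Si](C)(C)OCCCC(=O)[C@H]1CC(C)(C)[C@@H]1CCC2(C)OCCO2 | intermediate
18 | tert-butyl[(4-{(1S,2R)-3,3-dimethyl-2-[2-(2-methyl-1,3-dioxolan-2-yl)ethyl]cyclobutyl}pent-4-en-1-yl)oxy]dimethylsilane | C=C(CCCO[Si](C)(C)C(C)(C)C)[C@H]1CC(C)(C)[C@@H]1CCC2(C)OCCO2 | intermediate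
19 | 4-[(1S,2R)-3,3-dimethyl-2-(3-oxobutyl)cyclobutyl]pent-4-en-1-ol | C=C(CCCO)[C@H]1CC(C)(C)[C@@H]1CCC(C)=O | intermediate
20 | linoleic acid, (9Z,12Z)-octadeca-9,12-dienoic acid | CCCCC/C=C\C/C=C\CCCCCCCC(=O)O | starting material
21 | IN0146, 4-[(1S,2R)-3,3-dimethyl-2-(3-oxobutyl)cyclobutyl]pent-4-en-1-yl (9Z,12Z)-octadeca-9,12-dienoate | C=C(CCCOC(=O)CCCCCCC/C=C\C/C=C\CCCCC)[C@H]1CC(C)(C)[C@@H]1CCC(C)=O | target

Total step count: 12. Longest linear sequence: 11 steps (1, then 3 to 12).

**Steps most likely to fail**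

**Step 3.**
- Facial discrimination by the auxiliary may be low on an acyclic trisubstituted alkene.
- The developing tertiary cation at C3 may lose a proton, giving ene-type acylation instead of ring closure.
- Collidinium triflate may open the ketal on heating.
- C2 may erode during hydrolysis of the hindered iminium salt.

The fallback sets out from 2 and comes back at 8. Dichloroketene (Cl3CCOCl, Zn(Cu), Et2O–DME) is a more reactive ketene equivalent with the same regiochemical bias. It should give rac-2,2-dichloro-3,3-dimethyl-4-[2-(2-methyl-1,3-dioxolan-2-yl)ethyl]cyclobutan-1-one F1. Reductive dechlorination with Zn and NH4Cl in MeOH then gives rac-3,3-dimethyl-2-[2-(2-methyl-1,3-dioxolan-2-yl)ethyl]cyclobutan-1-one F2. The enantiomers are separated by adding lithiated (S)-N,S-dimethyl-S-phenylsulfoximine (n-BuLi, THF, −78 °C), which should attack anti to the C2 chain. This gives two carbinols separable by chromatography: (1R,2S)-3,3-dimethyl-1-{[(S)-N-methyl-S-phenylsulfonimidoyl]methyl}-2-[2-(2-methyl-1,3-dioxolan-2-yl)ethyl]cyclobutan-1-ol F3, and its (1S,2R)-configured ring diastereomer, (1S,2R)-3,3-dimethyl-1-{[(S)-N-methyl-S-phenylsulfonimidoyl]methyl}-2-[2-(2-methyl-1,3-dioxolan-2-yl)ethyl]cyclobutan-1-ol F4. Thermolysis of F3 in refluxing toluene reverses the addition under neutral conditions and releases 8.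

**Step 4.** Heating with the titanium reagent may cause partial loss of configuration at C2, or conversion of the flanked carbonyl may be incomplete. The fallback sets out from 8 and comes back at 9 by a two-stage Peterson olefination. The weakly basic organocerium reagent from Me3SiCH2MgCl and CeCl3 (THF, −78 °C) adds to the carbonyl faster than it enolises it. This gives (1R,2S)-3,3-dimethyl-2-[2-(2-methyl-1,3-dioxolan-2-yl)ethyl]-1-[(trimethylsilyl)methyl]cyclobutan-1-ol F5, in which C2 is no longer next to a carbonyl. Syn elimination with KH in THF then gives 9.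

**Step 7.** The trans preference at equilibrium may be insufficient, or the aldehyde may undergo competing aldol self-condensation under base. The fallback sets out from 12 and comes back at 17, moving the stereochemical correction to the ketone, whose larger acyl group should raise the trans preference and which cannot self-condense as easily. Grignard reagent 15 is added to 12 to give 4-[(tert-butyldimethylsilyl)oxy]-1-{(1R,2R)-3,3-dimethyl-2-[2-(2-methyl-1,3-dioxolan-2-yl)ethyl]cyclobutyl}butan-1-ol F6. Dess–Martin oxidation gives 4-[(tert-butyldimethylsilyl)oxy]-1-{(1R,2R)-3,3-dimethyl-2-[2-(2-methyl-1,3-dioxolan-2-yl)ethyl]cyclobutyl}butan-1-one F7. Equilibration with NaOMe in MeOH then converts F7 into 17.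

**Further compounds**
F1 | step 3 | rac-2,2-dichloro-3,3-dimethyl-4-[2-(2-methyl-1,3-dioxolan-2-yl)ethyl]cyclobutan-1-one | O=C1C(Cl)(Cl)C(C)(C)C1CCC2(C)OCCO2
F2 | step 3 | rac-3,3-dimethyl-2-[2-(2-methyl-1,3-dioxolan-2-yl)ethyl]cyclobutan-1-one | O=C1CC(C)(C)C1CCC2(C)OCCO2
F3 | step 3 | (1R,2S)-3,3-dimethyl-1-{[(S)-N-methyl-S-phenylsulfonimidoyl]methyl}-2-[2-(2-methyl-1,3-dioxolan-2-yl)ethyl]cyclobutan-1-ol | O[C@]1(C[S@@](=O)(=NC)c2ccccc2)CC(C)(C)[C@@H]1CCC3(C)OCCO3
F4 | step 3 | (1S,2R)-3,3-dimethyl-1-{[(S)-N-methyl-S-phenylsulfonimidoyl]methyl}-2-[2-(2-methyl-1,3-dioxolan-2-yl)ethyl]cyclobutan-1-ol | O[C@@]1(C[S@@](=O)(=NC)c2ccccc2)CC(C)(C)[C@H]1CCC3(C)OCCO3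
F5 | step 4 | (1R,2S)-3,3-dimethyl-2-[2-(2-methyl-1,3-dioxolan-2-yl)ethyl]-1-[(trimethylsilyl)methyl]cyclobutan-1-ol | O[C@]1(C[Si](C)(C)C)CC(C)(C)[C@@H]1CCC2(C)OCCO2
F6 | step 7 | 4-[(tert-butyldimethylsilyl)oxy]-1-{(1R,2R)-3,3-dimethyl-2-[2-(2-methyl-1,3-dioxolan-2-yl)ethyl]cyclobutyl}butan-1-ol | CC(C)(C)[Si](C)(C)OCCCC(O)[C@@H]1CC(C)(C)[C@@H]1CCC2(C)OCCO2
F7 | step 7 | 4-[(tert-butyldimethylsilyl)oxy]-1-{(1R,2R)-3,3-dimethyl-2-[2-(2-methyl-1,3-dioxolan-2-yl)ethyl]cyclobutyl}butan-1-one | CC(C)(C)[Si](C)(C)OCCCC(=O)[C@@H]1CC(C)(C)[C@@H]1CCC2(C)OCCO2
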